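A small charge of initiator, 0.12 mM on Tuesday and 0.50 mM on Monday, was my way in to a flask charged with 0.25 mM and left for 15 h. Substrate, reagent and scavenger stood at the same charges in all three.

| flask | substrate | reagent | scavenger | initiator | remark | time |
|---|---|---|---|---|---|---|
| Tuesday's | 10 mM | 25 mM | 12 mM | 0.12 mM | run made earlier |  |
| Monday's | 10 mM | 25 mM | 12 mM | 0.50 mM | run made earlier |  |
| Thursday's | 5 mM | 25 mM | 12 mM | 0.25 mM | run made earlier |  |
| flask | 10 mM | 25.0 mM | 12.0 mM | 0.25 mM |  | 15 h |

| run | time / h | substrate / % | target / % |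
|---|---|---|---|
| Tuesday's | 0.667 | 97.5 | 2.4 |
| Tuesday's | 2.00 | 94.9 | 5.1 |
| Tuesday's | 3.00 | 93.2 | 6.7 |
| Tuesday's | 5.00 | 91.4 | 8.9 |
| Tuesday's | 8.00 | 87.9 | 11.6 |
| Tuesday's | 10.0 | 87.4 | 13.3 |
| Tuesday's | 12.0 | 85.8 | 14.6 |
| Monday's | 0.667 | 96.3 | 4.3 |
| Monday's | 2.00 | 91.9 | 8.0 |
| Monday's | 3.00 | 89.4 | 9.3 |
| Monday's | 5.00 | 86.8 | 13.1 |
| Monday's | 8.00 | 83.2 | 16.9 |
| Monday's | 10.0 | 81.0 | 19.0 |
| Monday's | 12.0 | 79.0 | 20.6 |
| Thursday's | 1.00 | 93.9 | 6.8 |
| Thursday's | 2.00 | 90.3 | 9.7 |
| Thursday's | 3.00 | 87.8 | 12.6 |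
| Thursday's | 6.00 | 82.4 | 18.0 |
| Thursday's | 12.0 | 74.2 | 25.3 |

(each reading ± 0.3 percentage points)

- part of the substrate that has reacted at 15 h
- share of the unused reagent that is free and not bound as idle adduct, at 15 h

I took the fraction of the substrate charged that had reacted as the mean of what the substrate and target columns gave. At 12.0 h that was 14.4 % on Tuesday and 20.8 % on Monday. Both were read at the same hour, so their ratio, 1.44, compares the two charges at that hour; it does not hold for every hour, for at 0.667 h the same ratio read 1.63. The logarithm of the ratio at 12.0 h over the logarithm of the initiator ratio is the initiator order at that hour, the apparent reaction order in initiator: 0.258, a reading with the scatter of 0.3 percentage points in it.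

Carried from Tuesday's charge to 0.25 mM, it gave 17.4 % at 12.0 h. Stretched to 15 h by the square root of time, that became 19.5 %, a number I could commit to. The weak link was the square root, so I replaced it. Between 3.00 h and 12.0 h the two runs read a mean time exponent of 0.539, which gave 19.6 %. The earlier runs do not show bound reagent, so I reckoned no free share.

The forecast gave 19.5 %, within 18.3 % to 20.7 %, which is below mine. For the free share it gave 70 %, within 40 % to 97 %, “which is a guess”.

The flask gave 19.7 % reacted and 99.5 % free, so the forecast's free share stood 29 points below it. Idle adduct in the flask held 0.113 mM at 15.0 h.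

    initiator → 2 initiating radical (k = 5.40 × 10⁻⁷ s⁻¹)
    substrate + initiating radical → capped initiator + first chain carrier (k = 2.20 × 10⁵ M⁻¹ s⁻¹)
    reagent + first chain carrier ⇌ target + second chain carrier (K = 0.0440, k = 6700 M⁻¹ s⁻¹)
    substrate + second chain carrier → released group + first chain carrier (k = 4000 M⁻¹ s⁻¹)
    2 first chain carrier → ended chains (k = 9.00 × 10⁷ M⁻¹ s⁻¹)
    reagent + released group ⇌ idle adduct, settled at all times (K = 31.0 M⁻¹)
    scavenger + released group → scavenged by-product (k = 0.0130 M⁻¹ s⁻¹)

For the neighbouring flask, charged with 0.62 mM of initiator and otherwise unchanged, I multiplied this flask's 19.7 % by the initiator ratio raised to 0.258, the order read at 12.0 h, a factor of 1.26, and had 24.8 %. That neighbouring flask gave 24.8 % reacted at 15 h, with 99.4 % of its unused reagent free.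

Readings and results are calculated with made-up constants; the scatter is artificial.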